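**Plan**

- Ring A is numbered C1 (aroyl), C2 (OH), C3 (H), C4 (OH), C5 (prenyl), C6 (OMe). The target has no stereocentre and no stereogenic alkene, so no stereochemistry has to be set.
- Feature used: C6 is the only oxygen-bearing carbon of ring A with a carbon substituent on each side, and the C2 and C4 hydroxyls are mirror images across the C6···C3 axis. Ring A therefore maps onto a symmetric 1,5-diester whose ether methyl is in place before the ring exists.
- Cuts, in retrosynthetic order: the bond from the ketone carbon to ring B (ester plus aryllithium); the benzylic CH2–CH= bond of the prenyl group (benzylic bromide plus alkenyl Grignard reagent); the ring A bonds C1–C2 and C5–C4 (double C-acylation of a 3-methoxyglutaconate by a malonyl unit).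
- Forward order: enol ether of acetonedicarboxylate, ring A closed as a symmetric dihydroxy-methoxy-isophthalate, MOM protection, half-saponification to break the symmetry, carboxyl to CH2Br to prenyl, remaining ester to ketone with the ring B aryllithium, global MOM removal. Ring B is bought as a bromophenol.

Key step: step 2

**Step 1**
Reactants: 1 dimethyl 3-oxopentanedioate (dimethyl 1,3-acetonedicarboxylate)
Product: 2 dimethyl (E)-3-methoxypent-2-enedioate
Conditions: HC(OMe)3 (2 equiv), conc. H2SO4 (cat.), neat, 25 → 60 °C; vacuum distillation
Reagents that add atoms: trimethyl orthoformate, COC(OC)OC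
Why: Acid-catalysed ketalisation by the orthoester followed by loss of methanol on distillation should give the conjugated (E)-β-methoxy enoate, the standard enol ether formation from a β-keto ester.

**Step 2**
Reactants: 2 dimethyl (E)-3-methoxypent-2-enedioate; 3 bis(2,4,6-trichlorophenyl) malonate
Product: 6 dimethyl 4,6-dihydroxy-2-methoxyisophthalate, via aryloxycarbonyl ketene 4 (not isolated), via acyclic C-acylated triester 5 (not isolated)
Conditions: NaH (3.3 equiv), THF, 0 °C; 3 (1.05 equiv) added slowly in THF; 0 → 65 °C; then 1 M HCl
Reagents that add atoms: none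
Why: Proposed new method: NaH turns 2 into its delocalised sodium dienolate and 3 into its enolate, which loses trichlorophenoxide (E1cB) to give ketene 4; the terminal carbon of the dienolate adds to the ketene carbonyl to give the enolate of 5 and with it the future C1–C2 bond (direct attack on an aryl ester of 3 would lead to the same adduct). In that enolate the charge is relayed through the methoxy-bearing carbon to the other ester-bearing carbon, which attacks the remaining trichlorophenyl ester in a 6-exo-trig Dieckmann-type closure (future C5–C4 bond), and the cyclic dione enolises irreversibly to arene 6. The closest known reactions are the cyclocondensations of bis(2,4,6-trichlorophenyl) malonates with 1,3-dinucleophiles and the classical Claisen–Dieckmann route from 3-oxoglutarate and malonate esters to phloroglucinol dicarboxylates. The step needs C-acylation at both termini and not O-acylation: the oxygen on the central carbon is already a methyl ether, so the usual pyranone closure through it cannot occur, any ester-enolate O-acylation gives a ketene acetal that is itself an acyl donor and can revert, and aromatisation is the thermodynamic sink. Both partners are symmetric, so no regiochemical choice arises, and no stereocentre is formed (the alkene geometry of 2 is erased).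

**Step 3**
Reactants: 6 dimethyl 4,6-dihydroxy-2-methoxyisophthalate
Product: 7 dimethyl 2-methoxy-4,6-bis(methoxymethoxy)isophthalate
Conditions: NaH (2.4 equiv), MOMCl (2.6 equiv), DMF, 0 → 25 °C
Reagents that add atoms: chloromethyl methyl ether, COCCl
Why: Williamson-type O-alkylation of both sodium phenoxides should give acetal ethers that tolerate hydroxide, borane and the organometallic reagents used later and that fall off together at the end.

**Step 4**
Reactants: 7 dimethyl 2-methoxy-4,6-bis(methoxymethoxy)isophthalate
Product: 8 2-methoxy-3-(methoxycarbonyl)-4,6-bis(methoxymethoxy)benzoic acid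
Conditions: KOH (1.05 equiv), MeOH–H2O (4:1), reflux; then 1 M HCl to pH 3–4 at 0 °C
Reagents that add atoms: potassium hydroxide, [K+].[OH-]
Why: Saponification with one equivalent of hydroxide should stop largely at the half-ester because the carboxylate formed first lowers the electrophilicity of the second ester, as in the half-hydrolysis of dimethyl isophthalates, and the two esters are equivalent so either one gives the same acid.

**Step 5**
Reactants: 8 2-methoxy-3-(methoxycarbonyl)-4,6-bis(methoxymethoxy)benzoic acid
Product: 9 methyl 3-(hydroxymethyl)-2-methoxy-4,6-bis(methoxymethoxy)benzoate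
Conditions: BH3·SMe2 (2 equiv), THF, 0 → 25 °C; MeOH quench, aqueous work-up
Reagents that add atoms: none
Why: Borane reduces a carboxylic acid through its acyloxyborane far faster than a methyl ester, so this chemoselective borane reduction should convert only the free carboxyl into CH2OH.

**Step 6**
Reactants: 9 methyl 3-(hydroxymethyl)-2-methoxy-4,6-bis(methoxymethoxy)benzoate
Product: 10 methyl 3-(bromomethyl)-2-methoxy-4,6-bis(methoxymethoxy)benzoate
Conditions: CBr4 (1.3 equiv), PPh3 (1.3 equiv), CH2Cl2, 0 °C; short silica plug, used at once
Reagents that add atoms: carbon tetrabromide, BrC(Br)(Br)Br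
Why: The Appel reaction replaces the benzylic hydroxyl by bromide under neutral conditions that spare the MOM ethers, and the ester, conjugated with all three ring oxygens, should temper ionisation of the benzylic bromide.

**Step 7**
Reactants: 10 methyl 3-(bromomethyl)-2-methoxy-4,6-bis(methoxymethoxy)benzoate; 11 2-methylprop-1-enylmagnesium bromide
Product: 12 methyl 2-methoxy-4,6-bis(methoxymethoxy)-3-(3-methylbut-2-en-1-yl)benzoate
Conditions: 11 (1.5 equiv), CuI (10 mol %), THF, −30 → 0 °C
Reagents that add atoms: none
Why: Copper-catalysed sp3–sp2 cross-coupling of a benzylic bromide with an alkenyl Grignard reagent (Kochi-type) should form the CH2–CH= bond of the prenyl group at a temperature at which the di-ortho-substituted ester is not attacked.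

**Step 8**
Reactants: 13 4-bromo-2-methoxyphenol
Product: 14 4-bromo-2-methoxy-1-(methoxymethoxy)benzene
Conditions: NaH (1.2 equiv), MOMCl (1.2 equiv), THF, 0 → 25 °C
Reagents that add atoms: chloromethyl methyl ether, COCCl
Why: Williamson-type O-alkylation of the phenoxide gives a MOM ether that withstands n-BuLi at −78 °C and matches the protecting groups of ring A.

**Step 9**
Reactants: 14 4-bromo-2-methoxy-1-(methoxymethoxy)benzene; 12 methyl 2-methoxy-4,6-bis(methoxymethoxy)-3-(3-methylbut-2-en-1-yl)benzoate
Product: 16 [3-methoxy-4-(methoxymethoxy)phenyl][2-methoxy-4,6-bis(methoxymethoxy)-3-(3-methylbut-2-en-1-yl)phenyl]methanone, via aryllithium 15 (not isolated)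
Conditions: 14 (1.3 equiv), n-BuLi (1.25 equiv), THF, −78 °C; then 12 (1.0 equiv), −78 → −30 °C; sat. aq NH4Cl
Reagents that add atoms: none
Why: Bromine–lithium exchange gives the unhindered aryllithium 15, which should add once to the ester (acyl substitution by an organolithium) because the tetrahedral lithium alkoxide is chelated by the ortho ethers and the di-ortho-substituted benzophenone released from it resists a second addition.

**Step 10**
Reactants: 16 [3-methoxy-4-(methoxymethoxy)phenyl][2-methoxy-4,6-bis(methoxymethoxy)-3-(3-methylbut-2-en-1-yl)phenyl]methanone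
Product: 17 [4,6-dihydroxy-2-methoxy-3-(3-methylbut-2-en-1-yl)phenyl](4-hydroxy-3-methoxyphenyl)methanone (CNP0197938.0)
Conditions: 3 M aq HCl, MeOH, 25 °C
Reagents that add atoms: none
Why: Acid-catalysed acetal exchange with methanol should remove all three MOM ethers at room temperature, conditions under which ortho-prenyl phenols are routinely unveiled without closure to the chroman.

**Compound list**

1 | dimethyl 3-oxopentanedioate (dimethyl 1,3-acetonedicarboxylate) | COC(=O)CC(=O)CC(=O)OC | starting material
2 | dimethyl (E)-3-methoxypent-2-enedioate | COC(=O)/C=C(/OC)CC(=O)OC | intermediate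
3 | bis(2,4,6-trichlorophenyl) malonate | O=C(CC(=O)Oc1c(Cl)cc(Cl)cc1Cl)Oc1c(Cl)cc(Cl)cc1Cl | starting material
4 | 2,4,6-trichlorophenyl 3-oxoprop-2-enoate (aryloxycarbonyl ketene, not isolated) | O=C=CC(=O)Oc1c(Cl)cc(Cl)cc1Cl | intermediate
5 | dimethyl 3-methoxy-2-[3-oxo-3-(2,4,6-trichlorophenoxy)propanoyl]pent-3-enedioate (not isolated; present as its sodium enolate, drawn as the keto form, racemic at C2, alkene geometry mobile) | COC(=O)C(C(=O)CC(=O)Oc1c(Cl)cc(Cl)cc1Cl)C(OC)=CC(=O)OC | intermediate
6 | dimethyl 4,6-dihydroxy-2-methoxyisophthalate | COC(=O)c1c(O)cc(O)c(C(=O)OC)c1OC | intermediate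
7 | dimethyl 2-methoxy-4,6-bis(methoxymethoxy)isophthalate | COC(=O)c1c(OCOC)cc(OCOC)c(C(=O)OC)c1OC | intermediate
8 | 2-methoxy-3-(methoxycarbonyl)-4,6-bis(methoxymethoxy)benzoic acid | COC(=O)c1c(OCOC)cc(OCOC)c(C(=O)O)c1OC | intermediate
9 | methyl 3-(hydroxymethyl)-2-methoxy-4,6-bis(methoxymethoxy)benzoate | COC(=O)c1c(OCOC)cc(OCOC)c(CO)c1OC | intermediate
10 | methyl 3-(bromomethyl)-2-methoxy-4,6-bis(methoxymethoxy)benzoate | COC(=O)c1c(OCOC)cc(OCOC)c(CBr)c1OC | intermediate
11 | 2-methylprop-1-enylmagnesium bromide | CC(C)=C[Mg]Br | starting material
12 | methyl 2-methoxy-4,6-bis(methoxymethoxy)-3-(3-methylbut-2-en-1-yl)benzoate | COC(=O)c1c(OCOC)cc(OCOC)c(CC=C(C)C)c1OC | intermediate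
13 | 4-bromo-2-methoxyphenol | COc1cc(Br)ccc1O | starting material
14 | 4-bromo-2-methoxy-1-(methoxymethoxy)benzene | COCOc1ccc(Br)cc1OC | intermediate
15 | [3-methoxy-4-(methoxymethoxy)phenyl]lithium (not isolated) | COCOc1ccc([Li])cc1OC | intermediate
16 | [3-methoxy-4-(methoxymethoxy)phenyl][2-methoxy-4,6-bis(methoxymethoxy)-3-(3-methylbut-2-en-1-yl)phenyl]methanone | COCOc1ccc(C(=O)c2c(OCOC)cc(OCOC)c(CC=C(C)C)c2OC)cc1OC | intermediate
17 | [4,6-dihydroxy-2-methoxy-3-(3-methylbut-2-en-1-yl)phenyl](4-hydroxy-3-methoxyphenyl)methanone | COc1cc(C(=O)c2c(O)cc(O)c(CC=C(C)C)c2OC)ccc1O | target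

**Step count**

Total: 10 steps. Longest linear sequence: 9 steps (steps 1–7, 9 and 10); step 8 is a one-step side branch.

**Steps most likely to fail**

Step 2. The activated malonate may condense with itself through ketene 4, the dienolate may be acylated on oxygen faster than on carbon, or the sequence may stall at the open-chain stage 5. The fallback makes the two C–C bonds one at a time by known reactions. It leaves the route at 2: the sodium dienolate (NaH, THF, 0 °C, or MgCl2/Et3N in MeCN) is C-acylated with methyl 3-chloro-3-oxopropanoate and the product is isolated as dimethyl 3-methoxy-2-(3-methoxy-3-oxopropanoyl)pent-3-enedioate F1. This triester is then closed in a separate Dieckmann condensation (NaOMe, MeOH, reflux, acidic work-up), the classical phloroglucinol-dicarboxylate ring closure, and aromatisation brings the route back at 6.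

Step 7. Bromine–magnesium exchange at the electron-rich benzylic bromide may lead to Wurtz-type homocoupling, or the Grignard reagent may add to the ester. The fallback reverses the polarity of the coupling. From 10, zinc insertion (Zn dust, LiCl, THF, 25 °C) should give {[2-methoxy-3-(methoxycarbonyl)-4,6-bis(methoxymethoxy)phenyl]methyl}zinc bromide F2, an ester-tolerant benzylic nucleophile. Negishi coupling of this reagent with commercial 1-bromo-2-methylprop-1-ene (Pd(PPh3)4, a zerovalent palladium catalyst, THF, 50 °C) rejoins the route at 12.

Step 9. Addition to the di-ortho-substituted ester may be sluggish, so that on warming the aryllithium deprotonates the ring position between the two MOM ethers or adds a second time to liberated ketone. The fallback moves to the aldehyde oxidation level, starting from 12. LiAlH4 (THF, 0 °C) reduces the ester to [2-methoxy-4,6-bis(methoxymethoxy)-3-(3-methylbut-2-en-1-yl)phenyl]methanol F3, and MnO2 (CH2Cl2, 25 °C) oxidises this to 2-methoxy-4,6-bis(methoxymethoxy)-3-(3-methylbut-2-en-1-yl)benzaldehyde F4. Aryllithium 15 adds to this far more electrophilic carbonyl at −78 °C to give racemic [3-methoxy-4-(methoxymethoxy)phenyl][2-methoxy-4,6-bis(methoxymethoxy)-3-(3-methylbut-2-en-1-yl)phenyl]methanol F5, and Dess–Martin periodinane oxidation returns the route at 16.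

**Further compounds**

F1 | step 2 | dimethyl 3-methoxy-2-(3-methoxy-3-oxopropanoyl)pent-3-enedioate (keto form of an enolisable tautomer mixture, racemic at C2) | COC(=O)CC(=O)C(C(=O)OC)C(OC)=CC(=O)OC
F2 | step 7 | {[2-methoxy-3-(methoxycarbonyl)-4,6-bis(methoxymethoxy)phenyl]methyl}zinc bromide | COC(=O)c1c(OCOC)cc(OCOC)c(C[Zn]Br)c1OC
F3 | step 9 | [2-methoxy-4,6-bis(methoxymethoxy)-3-(3-methylbut-2-en-1-yl)phenyl]methanol | OCc1c(OCOC)cc(OCOC)c(CC=C(C)C)c1OC
F4 | step 9 | 2-methoxy-4,6-bis(methoxymethoxy)-3-(3-methylbut-2-en-1-yl)benzaldehyde | O=Cc1c(OCOC)cc(OCOC)c(CC=C(C)C)c1OC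
F5 | step 9 | [3-methoxy-4-(methoxymethoxy)phenyl][2-methoxy-4,6-bis(methoxymethoxy)-3-(3-methylbut-2-en-1-yl)phenyl]methanol (racemic) | COCOc1ccc(C(O)c2c(OCOC)cc(OCOC)c(CC=C(C)C)c2OC)cc1OC
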